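**Strategy.** Ring C is disconnected at two bonds, C2–C3 and C4=O, so that the O1–C2(H)=C3(aryl)–C4(=O) vinylogous ester fused to ring A at C4a/C8a comes from an aryl formate (O1–C2H=O) and an ortho diarylalkyne (C4≡C3). One acid-catalysed isomerisation, a formal formate–alkyne metathesis, moves the formyl oxygen to C4, joins the formyl carbon to C3 and closes the pyranone. Its precursor is a 4-methoxy-3,5-bis(triisopropylsilyloxy)phenyl formate carrying a (4-acetoxyphenyl)ethynyl group at its 2-position. The robust silyl ethers and the acetate then allow selective 4'-O-prenylation and a final fluoride deprotection.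

Key step: step 10

Remark: the target is taken as 5,7-dihydroxy-6-methoxy-4'-(3-methylbut-2-enyloxy)isoflavone; an oxete over C2, C3, C4 and the migrating oxygen would be bridged across ring C with a bridgehead alkene, so step 10 is planned as a stepwise oxygen relay, and triisopropylsilyl ethers are used because a 7-silyloxy group on a chromone is base-labile.

**Step 1**
Reactants: 1 2-methoxyresorcinol
Product: 2 2-methoxy-1,3-bis(triisopropylsilyloxy)benzene
Conditions: TIPSCl, imidazole, DMF, rt to 40 °C
Reagents that add atoms: triisopropylsilyl chloride, CC(C)[Si](Cl)(C(C)C)C(C)C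
Why: Imidazole-promoted silyl ether formation on both phenols is routine, and the bulky silyl groups should later withstand Lewis acid, amine base and mild methanolysis.

**Step 2**
Reactants: 2 2-methoxy-1,3-bis(triisopropylsilyloxy)benzene
Product: 4 4-methoxy-3,5-bis(triisopropylsilyloxy)phenol, via arylboronic pinacol ester 3 (not isolated)
Conditions: [Ir(OMe)(cod)]2 (1.5 mol %), 4,4'-di-tert-butyl-2,2'-bipyridine (3 mol %), B2pin2, THF, 80 °C; then NaBO3·4H2O, THF/H2O, rt
Reagents that add atoms: sodium perborate, [Na+].[Na+].O[B-]1(O)OO[B-](O)(O)OO1 (oxygen of the new hydroxyl); bis(pinacolato)diboron, CC1(C)OB(OC1(C)C)B1OC(C)(C)C(C)(C)O1 (boryl group of 3 only)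
Why: Iridium-catalysed C–H borylation (Hartwig–Miyaura type) is sterically controlled and should take the only C–H without an ortho substituent, para to the methoxy group, and perborate oxidation of the C–B bond then gives the phenol in the same flask.

**Step 3**
Reactants: 4 4-methoxy-3,5-bis(triisopropylsilyloxy)phenol
Product: 5 2-iodo-4-methoxy-3,5-bis(triisopropylsilyloxy)phenol
Conditions: NIS (1.0 equiv), CH2Cl2, −20 to 0 °C, dark
Reagents that add atoms: N-iodosuccinimide, O=C1CCC(=O)N1I
Why: Electrophilic aromatic iodination should occur at one of the two equivalent, strongly activated positions ortho to the free hydroxyl, the only open sites, so one equivalent of reagent gives a single mono-iodide.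

**Step 4**
Reactants: 5 2-iodo-4-methoxy-3,5-bis(triisopropylsilyloxy)phenol
Product: 6 2-[2-iodo-4-methoxy-3,5-bis(triisopropylsilyloxy)phenoxy]oxane (racemic)
Conditions: 3,4-dihydro-2H-pyran, PPTS (cat.), CH2Cl2, rt
Reagents that add atoms: 3,4-dihydro-2H-pyran, C1=COCCC1
Why: Acid-catalysed tetrahydropyranyl acetal formation masks the hydroxyl so that the later Sonogashira coupling can neither cyclise to a benzofuran nor pass the acetyl group between phenols; the new acetal carbon forms as a racemate, which is of no consequence in an otherwise achiral molecule.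

**Step 5**
Reactants: 7 4-iodophenol; 8 trimethylsilylacetylene
Product: 9 4-[(trimethylsilyl)ethynyl]phenol
Conditions: PdCl2(PPh3)2 (2 mol %), CuI (4 mol %), Et3N, THF, rt
Reagents that add atoms: none
Why: Sonogashira coupling of an unhindered aryl iodide proceeds at room temperature, and a para hydroxyl cannot cyclise onto the alkyne.

**Step 6**
Reactants: 9 4-[(trimethylsilyl)ethynyl]phenol
Product: 11 4-ethynylphenyl acetate, via 4-ethynylphenol 10 (not isolated)
Conditions: K2CO3 (cat.), MeOH, rt; concentrate; then Ac2O, pyridine, CH2Cl2, 0 °C to rt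
Reagents that add atoms: acetic anhydride, CC(=O)OC(C)=O
Why: Base-catalysed methanolysis of the alkynyl C–Si bond followed by acetylation of the phenol are both standard, and telescoping avoids storing the polymerisation-prone ethynylphenol.

**Step 7**
Reactants: 6 2-[2-iodo-4-methoxy-3,5-bis(triisopropylsilyloxy)phenoxy]oxane; 11 4-ethynylphenyl acetate
Product: 12 4-({3-methoxy-6-(oxan-2-yloxy)-2,4-bis[(triisopropylsilyl)oxy]phenyl}ethynyl)phenyl acetate (racemic)
Conditions: PdCl2(PPh3)2 (5 mol %), CuI (10 mol %), Et3N/DMF, 60 °C, degassed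
Reagents that add atoms: none
Why: Sonogashira coupling of an aryl iodide with a slim terminal alkyne should tolerate the two ortho substituents on gentle heating, and a tertiary amine in an aprotic medium leaves the aryl acetate, the acetal and the silyl ethers untouched.

**Step 8**
Reactants: 12 4-({3-methoxy-6-(oxan-2-yloxy)-2,4-bis[(triisopropylsilyl)oxy]phenyl}ethynyl)phenyl acetate
Product: 13 4-({6-hydroxy-3-methoxy-2,4-bis[(triisopropylsilyl)oxy]phenyl}ethynyl)phenyl acetate
Conditions: PPTS (0.2 equiv), MeOH/THF, rt to 40 °C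
Reagents that add atoms: none
Why: Acid-catalysed transacetalisation to methanol cleaves the very labile aryl tetrahydropyranyl ether, while pyridinium acid is too weak to affect the aryl acetate, the silyl ethers or the alkyne.

**Step 9**
Reactants: 13 4-({6-hydroxy-3-methoxy-2,4-bis[(triisopropylsilyl)oxy]phenyl}ethynyl)phenyl acetate
Product: 14 2-{[4-(acetyloxy)phenyl]ethynyl}-4-methoxy-3,5-bis[(triisopropylsilyl)oxy]phenyl formate
Conditions: HCO2H/Ac2O (premixed, 55 °C, 2 h, then cooled), pyridine, THF, −20 to 0 °C; non-basic work-up, used promptly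
Reagents that add atoms: acetic formic anhydride, CC(=O)OC=O (formyl group; made beforehand from formic acid, O=CO, and acetic anhydride, CC(=O)OC(C)=O)
Why: O-Formylation of a phenol with the mixed anhydride is the standard preparation of aryl formates, since acyl transfer occurs at the more electrophilic formyl carbon, and installing the formate only after the amine-mediated coupling avoids base-induced decarbonylation.

**Step 10**
Reactants: 14 2-{[4-(acetyloxy)phenyl]ethynyl}-4-methoxy-3,5-bis[(triisopropylsilyl)oxy]phenyl formate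
Product: 17 4'-acetoxy-6-methoxy-5,7-bis(triisopropylsilyloxy)isoflavone, via formyloxy deoxybenzoin 15 (not isolated), via 2-hydroxyisoflavanone 16 (not isolated)
Conditions: In(OTf)3 (10 mol %), H2O (10 mol %), ClCH2CH2Cl, 60 °C
Reagents that add atoms: none
Why: Proposed new method: In(OTf)3 activates the alkyne, whose positive charge is best carried at C4 because the silyloxy groups of ring A sit ortho and para to C4a, so the formyl oxygen adds to C4 (6-exo-dig) to give a 1,3-benzodioxin-2-ylium ion; the catalytic water opens this ion at C2 to formyloxy deoxybenzoin 15, whose enol carbon C3 then attacks the activated formate carbon C2 to give hemiacetal 16, and loss of water forms C2=C3 and returns the shuttle. A discrete oxete is not invoked, since a four-membered ring over C2, C3, C4 and oxygen would be bridged across ring C with a bridgehead alkene. The closest known reaction types are Lewis or Brønsted acid-catalysed alkyne–aldehyde and alkyne–ketone metathesis, ester-assisted alkyne hydration, and the Baker–Venkataraman acyl transfer with cyclodehydration that turns ortho-acyloxy aryl ketones into chromones. Ring C closes in the C3-to-C2 attack, a 6-(enolendo)-exo-trig closure, and no stereocenter remains because C2 and C3 of 16 both become sp2. The step needs carbonyl-oxygen attack at C4 to win over 5-endo attack of the ether oxygen at C3 and over loss of the formyl group; the electron-rich ring A, the weakly donating acetoxy ring B, the poor nucleophilicity of an ester ether oxygen and the small amount of water are expected to secure this.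

**Step 11**
Reactants: 17 4'-acetoxy-6-methoxy-5,7-bis(triisopropylsilyloxy)isoflavone
Product: 18 4'-hydroxy-6-methoxy-5,7-bis(triisopropylsilyloxy)isoflavone
Conditions: NH4OAc (excess), MeOH/THF, rt
Reagents that add atoms: none
Why: Ammonium acetate-mediated methanolysis (transesterification) is selective for aryl acetates, and this weak base should leave the hindered aryl triisopropylsilyl ethers and the pyranone intact, so only the 4'-phenol is freed.

**Step 12**
Reactants: 18 4'-hydroxy-6-methoxy-5,7-bis(triisopropylsilyloxy)isoflavone; 19 prenol (3-methylbut-2-en-1-ol)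
Product: 20 6-methoxy-4'-(3-methylbut-2-enyloxy)-5,7-bis(triisopropylsilyloxy)isoflavone
Conditions: PPh3, DIAD, THF, 0 °C to rt
Reagents that add atoms: none
Why: Mitsunobu etherification of the only free phenol at the primary carbon of prenol gives the unrearranged prenyl ether under neutral conditions that spare the silyl ethers.

**Step 13**
Reactants: 20 6-methoxy-4'-(3-methylbut-2-enyloxy)-5,7-bis(triisopropylsilyloxy)isoflavone
Product: 21 target
Conditions: Bu4NF (2.5 equiv), AcOH (2.5 equiv), THF, 0 °C
Reagents that add atoms: none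
Why: Fluoride-driven cleavage of both aryl Si–O bonds is fast, the acetic acid buffer protects the pyranone from base-induced ring opening, and the prenyl ether is inert to fluoride.

**Compound list**

1 | 2-methoxyresorcinol | COc1c(O)cccc1O | starting material
2 | 2-methoxy-1,3-bis(triisopropylsilyloxy)benzene | COc1c(O[Si](C(C)C)(C(C)C)C(C)C)cccc1O[Si](C(C)C)(C(C)C)C(C)C | intermediate
3 | 2-[4-methoxy-3,5-bis(triisopropylsilyloxy)phenyl]-4,4,5,5-tetramethyl-1,3,2-dioxaborolane | COc1c(O[Si](C(C)C)(C(C)C)C(C)C)cc(B2OC(C)(C)C(C)(C)O2)cc1O[Si](C(C)C)(C(C)C)C(C)C | intermediate (not isolated)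
4 | 4-methoxy-3,5-bis(triisopropylsilyloxy)phenol | COc1c(O[Si](C(C)C)(C(C)C)C(C)C)cc(O)cc1O[Si](C(C)C)(C(C)C)C(C)C | intermediate
5 | 2-iodo-4-methoxy-3,5-bis(triisopropylsilyloxy)phenol | COc1c(O[Si](C(C)C)(C(C)C)C(C)C)cc(O)c(I)c1O[Si](C(C)C)(C(C)C)C(C)C | intermediate
6 | 2-[2-iodo-4-methoxy-3,5-bis(triisopropylsilyloxy)phenoxy]oxane (racemic) | COc1c(O[Si](C(C)C)(C(C)C)C(C)C)cc(OC2CCCCO2)c(I)c1O[Si](C(C)C)(C(C)C)C(C)C | intermediate
7 | 4-iodophenol | Oc1ccc(I)cc1 | starting material
8 | trimethylsilylacetylene | C#C[Si](C)(C)C | starting material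
9 | 4-[(trimethylsilyl)ethynyl]phenol | C[Si](C)(C)C#Cc1ccc(O)cc1 | intermediate
10 | 4-ethynylphenol | C#Cc1ccc(O)cc1 | intermediate (not isolated)
11 | 4-ethynylphenyl acetate | CC(=O)Oc1ccc(C#C)cc1 | intermediate
12 | 4-({3-methoxy-6-(oxan-2-yloxy)-2,4-bis[(triisopropylsilyl)oxy]phenyl}ethynyl)phenyl acetate (racemic) | COc1c(O[Si](C(C)C)(C(C)C)C(C)C)cc(OC2CCCCO2)c(C#Cc2ccc(OC(C)=O)cc2)c1O[Si](C(C)C)(C(C)C)C(C)C | intermediate
13 | 4-({6-hydroxy-3-methoxy-2,4-bis[(triisopropylsilyl)oxy]phenyl}ethynyl)phenyl acetate | COc1c(O[Si](C(C)C)(C(C)C)C(C)C)cc(O)c(C#Cc2ccc(OC(C)=O)cc2)c1O[Si](C(C)C)(C(C)C)C(C)C | intermediate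
14 | 2-{[4-(acetyloxy)phenyl]ethynyl}-4-methoxy-3,5-bis[(triisopropylsilyl)oxy]phenyl formate | COc1c(O[Si](C(C)C)(C(C)C)C(C)C)cc(OC=O)c(C#Cc2ccc(OC(C)=O)cc2)c1O[Si](C(C)C)(C(C)C)C(C)C | intermediate (key-step precursor)
15 | 4-{2-[2-(formyloxy)-5-methoxy-4,6-bis(triisopropylsilyloxy)phenyl]-2-oxoethyl}phenyl acetate | COc1c(O[Si](C(C)C)(C(C)C)C(C)C)cc(OC=O)c(C(=O)Cc2ccc(OC(C)=O)cc2)c1O[Si](C(C)C)(C(C)C)C(C)C | intermediate (not isolated)
16 | 4-[2-hydroxy-6-methoxy-4-oxo-5,7-bis(triisopropylsilyloxy)chroman-3-yl]phenyl acetate (transient, configuration at C2 and C3 undefined) | COc1c(O[Si](C(C)C)(C(C)C)C(C)C)cc2OC(O)C(c3ccc(OC(C)=O)cc3)C(=O)c2c1O[Si](C(C)C)(C(C)C)C(C)C | intermediate (not isolated)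
17 | 4'-acetoxy-6-methoxy-5,7-bis(triisopropylsilyloxy)isoflavone | COc1c(O[Si](C(C)C)(C(C)C)C(C)C)cc2occ(-c3ccc(OC(C)=O)cc3)c(=O)c2c1O[Si](C(C)C)(C(C)C)C(C)C | intermediate (key-step product)
18 | 4'-hydroxy-6-methoxy-5,7-bis(triisopropylsilyloxy)isoflavone | COc1c(O[Si](C(C)C)(C(C)C)C(C)C)cc2occ(-c3ccc(O)cc3)c(=O)c2c1O[Si](C(C)C)(C(C)C)C(C)C | intermediate
19 | prenol (3-methylbut-2-en-1-ol) | CC(C)=CCO | starting material
20 | 6-methoxy-4'-(3-methylbut-2-enyloxy)-5,7-bis(triisopropylsilyloxy)isoflavone | COc1c(O[Si](C(C)C)(C(C)C)C(C)C)cc2occ(-c3ccc(OCC=C(C)C)cc3)c(=O)c2c1O[Si](C(C)C)(C(C)C)C(C)C | intermediate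
21 | 5,7-dihydroxy-6-methoxy-4'-(3-methylbut-2-enyloxy)isoflavone | COc1c(O)cc2occ(-c3ccc(OCC=C(C)C)cc3)c(=O)c2c1O | target

**Step count.** Total: 13 steps. Longest linear sequence: 11 steps (steps 1–4 and 7–13, from 2-methoxyresorcinol); steps 5–6 form the side branch.

**Steps most likely to fail**

Step 10 (the labelled step). The formyl group may be lost by hydrolysis or decarbonylation before the C–C bond forms, or the freed phenol may close 5-endo onto the alkyne. The fallback uses known chemistry and sets out from 13. Brønsted acid-catalysed Markovnikov hydration of the alkyne (TfOH cat., H2O, CF3CH2OH, rt to 40 °C) places the carbonyl next to the electron-rich ring A, because protonation at C3 leaves the cation at C4, and should give the ortho-hydroxy deoxybenzoin F1. Heating with N,N-dimethylformamide dimethyl acetal in toluene then installs C2 by enaminone formation and cyclisation, the classical deoxybenzoin route to isoflavones, and returns to the route at 17.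

Step 7. Slow oxidative addition at the electron-rich iodide flanked by two ortho oxygen substituents could let copper-mediated homocoupling of the alkyne dominate. The fallback sets out from 6 and builds the alkyne on ring A by homologation instead of cross-coupling. Iodine–lithium exchange (n-BuLi, THF, −78 °C) gives the aryllithium F2, a DMF quench gives the benzaldehyde F3, and Seyferth–Gilbert homologation with the Ohira–Bestmann reagent (K2CO3, MeOH) gives the terminal arylalkyne F4. Sonogashira coupling of this alkyne with purchased 4-iodophenyl acetate, an unhindered and activated iodide that couples at room temperature, returns to the route at 12.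

Step 11. Partial loss of the 7-silyl ether during acetate cleavage would expose the more acidic 7-hydroxyl to the Mitsunobu reaction. The fallback sets out from 17 and relies on the innate acidity order of the isoflavone hydroxyls. Removal of all three protecting groups (Bu4NF, THF; then K2CO3, MeOH) gives the trihydroxy isoflavone F5. Silylation of the most acidic 7-hydroxyl with one equivalent of TIPSCl (imidazole, DMF, 0 °C) gives the 7-silyl ether F6. Mitsunobu reaction with 19 at the 4'-hydroxyl, the 5-hydroxyl being held in a hydrogen bond to the C4 carbonyl, gives the prenyl ether F7, and Bu4NF/AcOH then arrives at the target 21.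

**Further compounds**

F1 | step 10 | 4-{2-[2-hydroxy-5-methoxy-4,6-bis(triisopropylsilyloxy)phenyl]-2-oxoethyl}phenyl acetate | COc1c(O[Si](C(C)C)(C(C)C)C(C)C)cc(O)c(C(=O)Cc2ccc(OC(C)=O)cc2)c1O[Si](C(C)C)(C(C)C)C(C)C
F2 | step 7 | [3-methoxy-6-(oxan-2-yloxy)-2,4-bis(triisopropylsilyloxy)phenyl]lithium | [Li]c1c(OC2CCCCO2)cc(O[Si](C(C)C)(C(C)C)C(C)C)c(OC)c1O[Si](C(C)C)(C(C)C)C(C)C
F3 | step 7 | 3-methoxy-6-(oxan-2-yloxy)-2,4-bis(triisopropylsilyloxy)benzaldehyde | COc1c(O[Si](C(C)C)(C(C)C)C(C)C)cc(OC2CCCCO2)c(C=O)c1O[Si](C(C)C)(C(C)C)C(C)C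
F4 | step 7 | 2-[2-ethynyl-4-methoxy-3,5-bis(triisopropylsilyloxy)phenoxy]oxane | COc1c(O[Si](C(C)C)(C(C)C)C(C)C)cc(OC2CCCCO2)c(C#C)c1O[Si](C(C)C)(C(C)C)C(C)C
F5 | step 11 | 5,7-dihydroxy-3-(4-hydroxyphenyl)-6-methoxychromen-4-one | COc1c(O)cc2occ(-c3ccc(O)cc3)c(=O)c2c1O
F6 | step 11 | 5-hydroxy-3-(4-hydroxyphenyl)-6-methoxy-7-(triisopropylsilyloxy)chromen-4-one | COc1c(O[Si](C(C)C)(C(C)C)C(C)C)cc2occ(-c3ccc(O)cc3)c(=O)c2c1O
F7 | step 11 | 5-hydroxy-6-methoxy-3-[4-(3-methylbut-2-enyloxy)phenyl]-7-(triisopropylsilyloxy)chromen-4-one | COc1c(O[Si](C(C)C)(C(C)C)C(C)C)cc2occ(-c3ccc(OCC=C(C)C)cc3)c(=O)c2c1O
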